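The benzoquinone ring (C1 carbonyl, C2 OMe, C3 H, C4 carbonyl, C5 methyl, C6 pentacosyl) carries its C2 and C4 oxygens meta, with the C5 methyl beside the C6 chain: a masked 4‑methyl‑5‑alkylresorcinol. The ring is therefore cut at C5–C6 and C3–C4. One base‑mediated Michael–Claisen [3+3] annulation joins the methyl‑bearing carbon of diethyl methylmalonate to the β‑carbon of (E)‑nonacos‑3‑en‑2‑one and closes the six‑membered carbocycle with both oxygens and both carbon substituents in place. The precursor is the linear C29 E‑enone, made from 1‑hexacosanol. Decarboxylation, dehydrogenation, para‑oxidation and O‑methylation finish the target.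

Key step: step 2

Remark: the target has no stereocentre and only endocyclic double bonds, so it is a single achiral structure; the stereocentres of intermediates 6–9 are transient and are left uncontrolled.

Step 1
Reactants: 1 1‑hexacosanol; 2 1‑(triphenyl‑λ5‑phosphanylidene)propan‑2‑one
Product: 4 (E)‑nonacos‑3‑en‑2‑one, via hexacosanal 3 (not isolated)
Conditions: IBX (3 equiv), EtOAc, 80 °C; filter warm; then 2 (1.3 equiv) in the filtrate, reflux
Reagents that add atoms: none
Why: IBX in hot ethyl acetate, where the waxy alcohol dissolves, should stop cleanly at the aldehyde, and the acetyl‑stabilised ylide then undergoes a Wittig olefination whose reversible oxaphosphetane formation delivers the E‑alkene; no stereocentre is formed.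

Step 2
Reactants: 4 (E)‑nonacos‑3‑en‑2‑one; 5 diethyl 2‑methylpropanedioate (diethyl methylmalonate)
Product: 7 ethyl 1‑methyl‑2,4‑dioxo‑6‑pentacosylcyclohexane‑1‑carboxylate (racemic cis/trans mixture), via diethyl 2‑methyl‑2‑(2‑oxononacosan‑4‑yl)propanedioate 6 (not isolated)
Conditions: 5 (1.2 equiv), NaOEt (1.2 equiv), EtOH/THF, rt; add 4 slowly, then reflux; cold aq. HCl
Reagents that add atoms: none
Why: Ethoxide deprotonates 5, and the soft, doubly stabilised tertiary carbanion adds reversibly in 1,4‑fashion to the β‑carbon of 4 (C5–C6 of the target ring) to give 6; proton exchange then gives the methyl‑side ketone enolate, which attacks one ester carbonyl, expels ethoxide (C3–C4) and ends as the sodium salt of the cyclic 1,3‑dione, the thermodynamic sink that pulls both equilibria forward. This is the same Michael–Claisen sequence as the classical dimedone and dihydroresorcinol syntheses from alk‑3‑en‑2‑ones and malonates. The ring closes in a 6‑(enolendo)‑exo‑trig mode. The two new stereocentres of 7 (quaternary C1 and C6) arise without external control as a racemic diastereomer mixture, which is acceptable because both are flattened later. The step needs 1,4‑ over 1,2‑addition and a single cyclisation regiochemistry: the stabilised nucleophile and reversibility secure the first, and the second follows because only the terminal methyl enolate can reach an ester through a six‑membered transition state, the internal α‑methylene offering only a four‑membered ring. Slow addition of 4 to the preformed malonate anion keeps enone self‑condensation down.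

Step 3
Reactants: 7 ethyl 1‑methyl‑2,4‑dioxo‑6‑pentacosylcyclohexane‑1‑carboxylate
Product: 9 4‑methyl‑5‑pentacosylcyclohexane‑1,3‑dione (racemic cis/trans mixture), via 1‑methyl‑2,4‑dioxo‑6‑pentacosylcyclohexane‑1‑carboxylic acid 8 (not isolated)
Conditions: aq. NaOH (4 equiv), EtOH/THF, reflux; then HCl to pH 1, 80 °C
Reagents that add atoms: none
Why: Hydroxide saponifies the ethyl ester while the 1,3‑dione sits as its enolate, which shields the neighbouring ketone from retro‑Claisen cleavage, and acidification gives the β‑keto acid that loses CO2 through the usual six‑membered cyclic transition state (β‑keto ester hydrolysis–decarboxylation); the methyl‑bearing carbon is reprotonated without control, which is of no consequence because both ring stereocentres disappear on aromatisation.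

Step 4
Reactants: 9 4‑methyl‑5‑pentacosylcyclohexane‑1,3‑dione
Product: 10 4‑methyl‑5‑pentacosylbenzene‑1,3‑diol
Conditions: 10% Pd/C (cat.), triglyme, 200 °C, N2 sweep
Reagents that add atoms: none
Why: A cyclohexane‑1,3‑dione is at the dihydroresorcinol oxidation level and should lose one molecule of H2 over palladium at this temperature to give the resorcinol (catalytic dehydrogenative aromatisation), with the gain in aromaticity as driving force and both stereocentres erased.

Step 5
Reactants: 10 4‑methyl‑5‑pentacosylbenzene‑1,3‑diol
Product: 11 2‑hydroxy‑5‑methyl‑6‑pentacosylcyclohexa‑2,5‑diene‑1,4‑dione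
Conditions: (KO3S)2NO (2.5 equiv), KH2PO4 buffer, Aliquat 336 (cat.), CHCl3/H2O, rt; acidify on work‑up
Reagents that add atoms: potassium nitrosodisulfonate (Fremy's salt), [K+].[K+].[O]N(S(=O)(=O)[O-])S(=O)(=O)[O-]
Why: In this Teuber oxidation the nitrosodisulfonate radical abstracts a phenolic hydrogen and a second equivalent couples through oxygen at C6 of 10, the only unsubstituted carbon para to a hydroxyl, so that loss of imidodisulfonate gives the p‑quinone while the other hydroxyl survives as the 2‑hydroxy group, as known for orcinol; the quaternary ammonium salt carries the oxidant to the lipophilic substrate.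

Step 6
Reactants: 11 2‑hydroxy‑5‑methyl‑6‑pentacosylcyclohexa‑2,5‑diene‑1,4‑dione
Product: 12 2‑methoxy‑5‑methyl‑6‑pentacosylcyclohexa‑2,5‑diene‑1,4‑dione (target)
Conditions: MeOH (excess), H2SO4 (cat.), CHCl3, 60 °C
Reagents that add atoms: methanol, CO
Why: The 2‑hydroxyquinone is a vinylogous carboxylic acid, so acid‑catalysed addition of methanol at C2 and loss of water (Fischer‑type etherification) should give the methyl ether under thermodynamic control, which favours the 2‑methoxy‑1,4‑quinone over the o‑quinone ether and leaves the fully substituted C5=C6 bond untouched.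

Compound list
1 | 1‑hexacosanol | CCCCCCCCCCCCCCCCCCCCCCCCCCO | starting material
2 | 1‑(triphenyl‑λ5‑phosphanylidene)propan‑2‑one | CC(=O)C=P(c1ccccc1)(c1ccccc1)c1ccccc1 | starting material
3 | hexacosanal | CCCCCCCCCCCCCCCCCCCCCCCCCC=O | intermediate
4 | (E)‑nonacos‑3‑en‑2‑one | CC(=O)/C=C/CCCCCCCCCCCCCCCCCCCCCCCCC | intermediate
5 | diethyl 2‑methylpropanedioate | CCOC(=O)C(C)C(=O)OCC | starting material
6 | diethyl 2‑methyl‑2‑(2‑oxononacosan‑4‑yl)propanedioate (racemic) | CCCCCCCCCCCCCCCCCCCCCCCCCC(CC(C)=O)C(C)(C(=O)OCC)C(=O)OCC | intermediate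
7 | ethyl 1‑methyl‑2,4‑dioxo‑6‑pentacosylcyclohexane‑1‑carboxylate (racemic, both diastereomers) | CCOC(=O)C1(C)C(=O)CC(=O)CC1CCCCCCCCCCCCCCCCCCCCCCCCC | intermediate
8 | 1‑methyl‑2,4‑dioxo‑6‑pentacosylcyclohexane‑1‑carboxylic acid (racemic, both diastereomers) | OC(=O)C1(C)C(=O)CC(=O)CC1CCCCCCCCCCCCCCCCCCCCCCCCC | intermediate
9 | 4‑methyl‑5‑pentacosylcyclohexane‑1,3‑dione (racemic, cis and trans) | CC1C(=O)CC(=O)CC1CCCCCCCCCCCCCCCCCCCCCCCCC | intermediate
10 | 4‑methyl‑5‑pentacosylbenzene‑1,3‑diol | Cc1c(O)cc(O)cc1CCCCCCCCCCCCCCCCCCCCCCCCC | intermediate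
11 | 2‑hydroxy‑5‑methyl‑6‑pentacosylcyclohexa‑2,5‑diene‑1,4‑dione | CCCCCCCCCCCCCCCCCCCCCCCCCC1=C(C)C(=O)C=C(O)C1=O | intermediate
12 | 2‑methoxy‑5‑methyl‑6‑pentacosylcyclohexa‑2,5‑diene‑1,4‑dione | CCCCCCCCCCCCCCCCCCCCCCCCCC1=C(C)C(=O)C=C(OC)C1=O | target

Total step count: 6. Longest linear sequence: 6 steps (1 to 12).

Steps most likely to fail

Step 2. The congested tertiary malonate carbanion may add slowly and reversibly, so that retro‑Michael reaction and self‑condensation of the enone outrun ring closure. The fallback sets out from 4 and returns at 7. The enone is annulated with unsubstituted diethyl malonate (NaOEt, EtOH/THF, reflux), a far less hindered donor. This passes through diethyl 2‑(2‑oxononacosan‑4‑yl)propanedioate F1 (not isolated) and gives ethyl 2,4‑dioxo‑6‑pentacosylcyclohexane‑1‑carboxylate F2. F2 is then converted into its dianion (LDA, 2.2 equiv, THF/DMPU, −40 to 0 °C) and treated with MeI (1 equiv). Alkylation should occur at the last‑formed, ester‑stabilised carbanion (C1) and not at the dione enolate, giving 7.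

Step 4. Dehydrogenation may stall, or hydrogen released on the catalyst may be transferred back, giving disproportionation and loss of a ring oxygen. The fallback sets out from 9 and returns at 10. Iodine in methanol with trimethyl orthoformate (THF co‑solvent, reflux) should aromatise the ring by enol‑ether formation, α‑iodination and loss of HI, giving 1,5‑dimethoxy‑2‑methyl‑3‑pentacosylbenzene F3. BBr3 in CH2Cl2 (0 °C to rt) then cleaves both methyl ethers to give 10.

Step 5. Mass transfer between the aqueous radical salt and the waxy phenol may be so slow that the oxidant decomposes before conversion is complete, and the amphiphilic hydroxyquinone anion may cause emulsions. The fallback sets out from 10 and returns at 11. C‑Nitrosation at the same para carbon (isoamyl nitrite, HCl, EtOH/THF, 0 °C) should give 4‑methyl‑6‑nitroso‑5‑pentacosylbenzene‑1,3‑diol F4. Reduction with Na2S2O4 in aqueous THF gives 4‑amino‑6‑methyl‑5‑pentacosylbenzene‑1,3‑diol F5. Oxidation with FeCl3 in aqueous HCl/THF gives the quinone monoimine 5‑hydroxy‑4‑imino‑2‑methyl‑3‑pentacosylcyclohexa‑2,5‑dien‑1‑one F6 (not isolated), which hydrolyses in the same acidic medium to 11.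

Further compounds
F1 | step 2 | diethyl 2‑(2‑oxononacosan‑4‑yl)propanedioate (racemic) | CCCCCCCCCCCCCCCCCCCCCCCCCC(CC(C)=O)C(C(=O)OCC)C(=O)OCC
F2 | step 2 | ethyl 2,4‑dioxo‑6‑pentacosylcyclohexane‑1‑carboxylate (racemic, both diastereomers) | CCOC(=O)C1C(=O)CC(=O)CC1CCCCCCCCCCCCCCCCCCCCCCCCC
F3 | step 4 | 1,5‑dimethoxy‑2‑methyl‑3‑pentacosylbenzene | Cc1c(OC)cc(OC)cc1CCCCCCCCCCCCCCCCCCCCCCCCC
F4 | step 5 | 4‑methyl‑6‑nitroso‑5‑pentacosylbenzene‑1,3‑diol | Cc1c(O)cc(O)c(N=O)c1CCCCCCCCCCCCCCCCCCCCCCCCC
F5 | step 5 | 4‑amino‑6‑methyl‑5‑pentacosylbenzene‑1,3‑diol | Cc1c(O)cc(O)c(N)c1CCCCCCCCCCCCCCCCCCCCCCCCC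
F6 | step 5 | 5‑hydroxy‑4‑imino‑2‑methyl‑3‑pentacosylcyclohexa‑2,5‑dien‑1‑one | CCCCCCCCCCCCCCCCCCCCCCCCCC1=C(C)C(=O)C=C(O)C1=N
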